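**Strategy.** The route rests on freeing ring A of the aryltetralin from both of its carbon substituents, C8a–C1 and C4a–C4 (tetralin numbering). One palladium/norbornene three-component coupling joins an aroyl chloride at C8a and dimethyl itaconate at C4a of 1-benzyloxy-4-iodo-2,3-dimethoxybenzene. It exploits the fact that the iodide-bearing C4a is flanked by the C5 methoxy group, so the C8a–H bond is the only ortho position open to palladation. The product, a 2-aroylbenzylidene succinate, already contains all carbons of the target. Asymmetric hydrogenation then sets C3, and closure of the C1–C2 bond between a benzhydryl cation and a silyl ketene acetal completes the saturated ring B.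

Key step: step 5

Remark: tetralin numbering is used for all late compounds (C1 diaryl methine on C8a, C2 and C3 bearing the one-carbon arms, C4 benzylic CH2 on C4a, OMe at C5 and C6, O at C7). The target is read as the all-trans (1R,2S,3S) isomer, and 4-benzyloxy-3-methoxybenzoic acid is taken as a purchasable starting material.

**Step 1**
Reactants: 1 2,3-dimethoxyphenol
Product: 2 triisopropyl(2,3-dimethoxyphenoxy)silane
Conditions: iPr3SiCl (1.1 equiv), imidazole (2 equiv), DMF, rt
Reagents that add atoms: chlorotriisopropylsilane, CC(C)[Si](Cl)(C(C)C)C(C)C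
Why: Standard O-silylation of a phenol; the bulky, poorly coordinating triisopropylsilyl ether is chosen because it shields C6 and does not direct lithiation in the next step.

**Step 2**
Reactants: 2 triisopropyl(2,3-dimethoxyphenoxy)silane
Product: 4 (4-iodo-2,3-dimethoxyphenoxy)triisopropylsilane, via aryllithium 3 (not isolated)
Conditions: n-BuLi (1.2 equiv), TMEDA (1.2 equiv), Et2O, 0 °C to rt; then I2 (1.3 equiv), THF, −78 °C to rt
Reagents that add atoms: iodine, II
Why: Directed ortho-metalation in which the C3 methoxy group is the only accessible directing group, so lithiation and iodine quench should place iodine at C4 alone; electrophilic iodination of the free phenol is avoided because C4 and C6 are both activated and a mixture would be likely.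

**Step 3**
Reactants: 4 (4-iodo-2,3-dimethoxyphenoxy)triisopropylsilane
Product: 6 1-benzyloxy-4-iodo-2,3-dimethoxybenzene, via tetrabutylammonium 4-iodo-2,3-dimethoxyphenoxide 5 (not isolated)
Conditions: Bu4NF (1.1 equiv), THF, 0 °C; then BnBr (1.3 equiv), rt
Reagents that add atoms: benzyl bromide, BrCc1ccccc1
Why: Fluoride cleavage of the aryl silyl ether gives the phenoxide, which undergoes Williamson benzylation in the same flask; the benzyl ether tolerates every later basic, hydridic and Lewis-acidic step and is removed by hydrogenolysis at the end.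

**Step 4**
Reactants: 7 4-benzyloxy-3-methoxybenzoic acid
Product: 8 4-benzyloxy-3-methoxybenzoyl chloride
Conditions: (COCl)2 (1.3 equiv), DMF (cat.), CH2Cl2, 0 °C to rt; used crude
Reagents that add atoms: oxalyl chloride, O=C(Cl)C(Cl)=O
Why: Acid chloride formation through the catalytic chloroiminium (Vilsmeier-type) species; the aryl benzyl ether is inert.

**Step 5**
Reactants: 6 1-benzyloxy-4-iodo-2,3-dimethoxybenzene; 8 4-benzyloxy-3-methoxybenzoyl chloride; 9 dimethyl itaconate
Product: 10 dimethyl (E)-2-{[4-benzyloxy-6-(4-benzyloxy-3-methoxybenzoyl)-2,3-dimethoxyphenyl]methylidene}butanedioate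
Conditions: Pd(OAc)2 (10 mol%), tri(2-furyl)phosphine (22 mol%), norbornene (2 equiv), Cs2CO3 (3 equiv), 8 (1.8 equiv), 9 (2 equiv), toluene, 90 °C; chromatography to isolate the pure E-benzylidene isomer
Reagents that add atoms: none
Why: Catellani reaction with ortho-acylation and Heck termination: zerovalent palladium inserts into the C–I bond of 6, norbornene carbopalladation and C–H palladation at the only free ortho carbon (future C8a, the other ortho carbon carrying the C5 methoxy group) give an aryl-norbornyl palladacycle, which 8 acylates through a tetravalent palladium species. With both ortho positions filled, norbornene is expelled by β-carbon elimination, and the aryl–palladium bond at the ipso carbon (future C4a) adds to the unsubstituted alkene terminus of 9, after which syn β-hydride elimination toward the benzylic side should give the conjugated benzylidene succinate. The closest known chemistry is the palladium/norbornene ortho-acylation of ortho-substituted aryl iodides with acyl chlorides or anhydrides terminated by acrylates. No ring is closed and no stereocentre is formed; the only stereo-element is the E alkene, expected because the aryl group avoids the ester on the same double bond. The step needs site selectivity, secured by the iodide position and the blocking methoxy group, and acylation of the palladacycle ahead of direct Heck coupling, helped by the ortho substituent, the weakly donating phosphine and the slowly inserting 1,1-disubstituted alkene. It also needs the product to survive, since its C2 methylene lies cis to the aroyl-bearing ring and could condense with the ketone under base, hence the nonpolar solvent, the carbonate base and no prolonged heating.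

**Step 6**
Reactants: 10 dimethyl (E)-2-{[4-benzyloxy-6-(4-benzyloxy-3-methoxybenzoyl)-2,3-dimethoxyphenyl]methylidene}butanedioate
Product: 11 dimethyl (2S)-2-{[4-benzyloxy-6-(4-benzyloxy-3-methoxybenzoyl)-2,3-dimethoxyphenyl]methyl}butanedioate
Conditions: [Rh(cod)((R,R)-Et-DuPhos)]BF4 (2 mol%), H2 (10 bar), MeOH, 25 °C
Reagents that add atoms: none
Why: Asymmetric hydrogenation of a β-aryl itaconate diester, in which the alkene and the carbonyl of the CH2-bound ester chelate the cationic rhodium centre and the ligand fixes the face of hydrogen delivery, setting C3 as S; benzyl ethers and the diaryl ketone are inert to this catalyst, and the antipodal ligand would be taken if a test run showed the opposite sense.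

**Step 7**
Reactants: 11 dimethyl (2S)-2-{[4-benzyloxy-6-(4-benzyloxy-3-methoxybenzoyl)-2,3-dimethoxyphenyl]methyl}butanedioate
Product: 12 dimethyl (2S)-2-({4-benzyloxy-6-[(4-benzyloxy-3-methoxyphenyl)(hydroxy)methyl]-2,3-dimethoxyphenyl}methyl)butanedioate, both carbinol epimers
Conditions: NaBH4 (1.5 equiv), MeOH/THF 1:1, 0 °C, short reaction time
Reagents that add atoms: none
Why: Borohydride reduction of the diaryl ketone with the methyl esters untouched at 0 °C; the configuration of the new carbinol centre does not matter because this carbon is ionised in the next step.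

**Step 8**
Reactants: 12 dimethyl (2S)-2-({4-benzyloxy-6-[(4-benzyloxy-3-methoxyphenyl)(hydroxy)methyl]-2,3-dimethoxyphenyl}methyl)butanedioate
Product: 14 dimethyl (1R,3S)-7-benzyloxy-1-(4-benzyloxy-3-methoxyphenyl)-5,6-dimethoxy-1,2,3,4-tetrahydronaphthalene-2,3-dicarboxylate as a mixture of C2 epimers, via bis-silylated ketene acetal 13 (not isolated)
Conditions: Me3SiCl (4 equiv), LiN(iPr)2 (2.4 equiv), THF, −78 °C; solvent exchange to pentane and filtration; Me3SiOTf (0.2 equiv), CH2Cl2, −78 to −40 °C; aq. NaHCO3; chromatography to remove any isomer with C1 trans to C3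
Reagents that add atoms: none
Why: Kinetic deprotonation by the hindered amide base should occur at the C2 methylene and not at the shielded C3 methine, and silylation in situ gives the ketene acetal and the silyl ether; catalytic Me3SiOTf then ionises the benzhydryl position, which is stabilised by two para-alkoxyaryl groups, and the cation is trapped intramolecularly in a six-membered closure (Mukaiyama-type SN1 alkylation of a silyl ketene acetal), with C1 set cis to C3 through a half-chair transition state that keeps the C3 ester pseudo-equatorial and turns the pendant aryl group away from C4.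

**Step 9**
Reactants: 14 dimethyl (1R,3S)-7-benzyloxy-1-(4-benzyloxy-3-methoxyphenyl)-5,6-dimethoxy-1,2,3,4-tetrahydronaphthalene-2,3-dicarboxylate (C2 epimers)
Product: 15 dimethyl (1R,2S,3S)-7-benzyloxy-1-(4-benzyloxy-3-methoxyphenyl)-5,6-dimethoxy-1,2,3,4-tetrahydronaphthalene-2,3-dicarboxylate
Conditions: NaOMe (0.5 equiv), MeOH/THF, rt to 50 °C
Reagents that add atoms: none
Why: Base-mediated epimerisation alpha to the esters under thermodynamic control moves the C2 ester into the equatorial position trans to both neighbours, while C3 already holds its favoured configuration relative to the fixed C1, so the all-trans diester should result without loss of optical purity.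

**Step 10**
Reactants: 15 dimethyl (1R,2S,3S)-7-benzyloxy-1-(4-benzyloxy-3-methoxyphenyl)-5,6-dimethoxy-1,2,3,4-tetrahydronaphthalene-2,3-dicarboxylate
Product: 16 [(1R,2S,3S)-7-benzyloxy-1-(4-benzyloxy-3-methoxyphenyl)-5,6-dimethoxy-1,2,3,4-tetrahydronaphthalene-2,3-diyl]dimethanol
Conditions: LiAlH4 (3 equiv), THF, 0 °C to rt
Reagents that add atoms: none
Why: Hydride reduction of both esters to primary alcohols, fast enough at 0 °C that no epimerisation is expected; aryl benzyl ethers and methyl ethers are stable.

**Step 11**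
Reactants: 16 [(1R,2S,3S)-7-benzyloxy-1-(4-benzyloxy-3-methoxyphenyl)-5,6-dimethoxy-1,2,3,4-tetrahydronaphthalene-2,3-diyl]dimethanol
Product: 17 (1R,2S,3S)-1-(4-hydroxy-3-methoxyphenyl)-2,3-bis(hydroxymethyl)-5,6-dimethoxy-1,2,3,4-tetrahydronaphthalen-7-ol (target)
Conditions: H2 (1 atm), Pd/C (10 wt%), EtOAc/MeOH, rt
Reagents that add atoms: none
Why: Catalytic hydrogenolysis of the two aryl benzyl ethers under neutral conditions; the benzylic C–C bonds, the methyl ethers, the alcohols and the three stereocentres are not affected.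

**Compound list**
1 | 2,3-dimethoxyphenol | COc1cccc(O)c1OC | starting material
2 | triisopropyl(2,3-dimethoxyphenoxy)silane | COc1cccc(O[Si](C(C)C)(C(C)C)C(C)C)c1OC | intermediate
3 | [2,3-dimethoxy-4-(triisopropylsilyloxy)phenyl]lithium (formed in the flask) | COc1c([Li])ccc(O[Si](C(C)C)(C(C)C)C(C)C)c1OC | intermediate
4 | (4-iodo-2,3-dimethoxyphenoxy)triisopropylsilane | COc1c(I)ccc(O[Si](C(C)C)(C(C)C)C(C)C)c1OC | intermediate
5 | tetrabutylammonium 4-iodo-2,3-dimethoxyphenoxide (formed in the flask) | COc1c(I)ccc([O-])c1OC.CCCC[N+](CCCC)(CCCC)CCCC | intermediate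
6 | 1-benzyloxy-4-iodo-2,3-dimethoxybenzene | COc1c(I)ccc(OCc2ccccc2)c1OC | intermediate
7 | 4-benzyloxy-3-methoxybenzoic acid | COc1cc(C(=O)O)ccc1OCc1ccccc1 | starting material
8 | 4-benzyloxy-3-methoxybenzoyl chloride | COc1cc(C(Cl)=O)ccc1OCc1ccccc1 | intermediate
9 | dimethyl itaconate | C=C(CC(=O)OC)C(=O)OC | starting material
10 | dimethyl (E)-2-{[4-benzyloxy-6-(4-benzyloxy-3-methoxybenzoyl)-2,3-dimethoxyphenyl]methylidene}butanedioate | COC(=O)C/C(C(=O)OC)=C\c1c(OC)c(OC)c(OCc2ccccc2)cc1C(=O)c1ccc(OCc2ccccc2)c(OC)c1 | intermediate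
11 | dimethyl (2S)-2-{[4-benzyloxy-6-(4-benzyloxy-3-methoxybenzoyl)-2,3-dimethoxyphenyl]methyl}butanedioate | COC(=O)C[C@@H](C(=O)OC)Cc1c(OC)c(OC)c(OCc2ccccc2)cc1C(=O)c1ccc(OCc2ccccc2)c(OC)c1 | intermediate
12 | dimethyl (2S)-2-({4-benzyloxy-6-[(4-benzyloxy-3-methoxyphenyl)(hydroxy)methyl]-2,3-dimethoxyphenyl}methyl)butanedioate, both carbinol epimers | COC(=O)C[C@@H](C(=O)OC)Cc1c(OC)c(OC)c(OCc2ccccc2)cc1C(O)c1ccc(OCc2ccccc2)c(OC)c1 | intermediate
13 | methyl (2S)-2-({4-benzyloxy-6-[(4-benzyloxy-3-methoxyphenyl)(trimethylsilyloxy)methyl]-2,3-dimethoxyphenyl}methyl)-4-methoxy-4-(trimethylsilyloxy)but-3-enoate (formed in the flask) | COC(O[Si](C)(C)C)=C[C@@H](C(=O)OC)Cc1c(OC)c(OC)c(OCc2ccccc2)cc1C(O[Si](C)(C)C)c1ccc(OCc2ccccc2)c(OC)c1 | intermediate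
14 | dimethyl (1R,3S)-7-benzyloxy-1-(4-benzyloxy-3-methoxyphenyl)-5,6-dimethoxy-1,2,3,4-tetrahydronaphthalene-2,3-dicarboxylate, C2 epimers | COc1cc([C@@H]2c3cc(OCc4ccccc4)c(OC)c(OC)c3C[C@H](C(=O)OC)C2C(=O)OC)ccc1OCc1ccccc1 | intermediate
15 | dimethyl (1R,2S,3S)-7-benzyloxy-1-(4-benzyloxy-3-methoxyphenyl)-5,6-dimethoxy-1,2,3,4-tetrahydronaphthalene-2,3-dicarboxylate | COc1cc([C@@H]2c3cc(OCc4ccccc4)c(OC)c(OC)c3C[C@H](C(=O)OC)[C@H]2C(=O)OC)ccc1OCc1ccccc1 | intermediate
16 | [(1R,2S,3S)-7-benzyloxy-1-(4-benzyloxy-3-methoxyphenyl)-5,6-dimethoxy-1,2,3,4-tetrahydronaphthalene-2,3-diyl]dimethanol | COc1cc([C@@H]2c3cc(OCc4ccccc4)c(OC)c(OC)c3C[C@H](CO)[C@H]2CO)ccc1OCc1ccccc1 | intermediate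
17 | (1R,2S,3S)-1-(4-hydroxy-3-methoxyphenyl)-2,3-bis(hydroxymethyl)-5,6-dimethoxy-1,2,3,4-tetrahydronaphthalen-7-ol | COc1cc([C@@H]2c3cc(O)c(OC)c(OC)c3C[C@H](CO)[C@H]2CO)ccc1O | target

**Step count.** Total: 11 steps. Longest linear sequence: 10 steps (steps 1–3 and 5–11, from 2,3-dimethoxyphenol); step 4 is the side branch.

**Steps most likely to fail**

Step 5. Acylation of the palladacycle may be outrun by direct Heck coupling of the aryl–palladium species or by reductive closure to a benzocyclobutene. The product may also be lost to base-induced aldol condensation between its C2 methylene and the new ketone. The fallback sets out from 6 and returns at 10 without palladium/norbornene chemistry. Iodine–magnesium exchange of 6 (iPrMgCl·LiCl, THF, −20 °C) and quench with DMF should give 4-benzyloxy-2,3-dimethoxybenzaldehyde F1. Addition of LiN(Me)CH2CH2NMe2 to F1 gives the lithium α-amino alkoxide F2, whose chelating side arm directs n-BuLi to the only ring position next to the masked formyl group (future C8a), giving the ortho-lithiated amino alkoxide F3. This is acylated with 4-benzyloxy-N,3-dimethoxy-N-methylbenzamide F4 (from 8, MeNH(OMe)·HCl, Et3N, CH2Cl2), and aqueous acid releases 4-benzyloxy-6-(4-benzyloxy-3-methoxybenzoyl)-2,3-dimethoxybenzaldehyde F5. Horner–Wadsworth–Emmons olefination of the aldehyde group with dimethyl 2-(dimethoxyphosphoryl)butanedioate (NaH, THF, 0 °C) should then give 10 as the E isomer, the diaryl ketone being inert to the stabilised phosphonate anion.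

Step 8. Deprotonation may compete at C3, or the cation may close with poor facial control, so that C1 is formed in both senses relative to C3 and optical purity is lost in the following equilibration. The fallback sets out from 11 and returns at 17; it sets C1 by hydrogenation instead. Kinetic enolisation of 11 at C2 (LiN(iPr)2, THF, −78 °C) and intramolecular aldol addition to the diaryl ketone should give dimethyl (3S)-7-benzyloxy-1-(4-benzyloxy-3-methoxyphenyl)-1-hydroxy-5,6-dimethoxy-1,2,3,4-tetrahydronaphthalene-2,3-dicarboxylate F6. Acid-catalysed dehydration (TsOH, toluene, 60 °C) gives dimethyl (3S)-7-benzyloxy-1-(4-benzyloxy-3-methoxyphenyl)-5,6-dimethoxy-3,4-dihydronaphthalene-2,3-dicarboxylate F7 with a C1=C2 double bond. Hydrogenation over Pd(OH)2/C (H2, 5 bar, EtOAc/MeOH) should deliver hydrogen to the face opposite the pseudo-axial C3 ester and cleave both benzyl ethers, giving dimethyl (1R,2R,3S)-7-hydroxy-1-(4-hydroxy-3-methoxyphenyl)-5,6-dimethoxy-1,2,3,4-tetrahydronaphthalene-2,3-dicarboxylate F8 with C1 cis to C3. NaOMe in MeOH epimerises C2 to dimethyl (1R,2S,3S)-7-hydroxy-1-(4-hydroxy-3-methoxyphenyl)-5,6-dimethoxy-1,2,3,4-tetrahydronaphthalene-2,3-dicarboxylate F9, and LiAlH4 reduction of F9 (THF, excess hydride for the two phenols) gives 17 directly.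

Step 6. The aryl ring with two ortho substituents is twisted out of the alkene plane and crowds the catalyst, so reduction may be slow or poorly face-selective; a co-eluting double-bond isomer would lower the selectivity further. The fallback sets out from 10 and returns at 11. Selective saponification of the non-conjugated, unhindered ester (LiOH, 1 equiv, THF/H2O, 0 °C) should give (E)-4-[4-benzyloxy-6-(4-benzyloxy-3-methoxybenzoyl)-2,3-dimethoxyphenyl]-3-(methoxycarbonyl)but-3-enoic acid F10. Carboxylate-directed asymmetric hydrogenation (Ru(OAc)2(BINAP) as the enantiomer chosen for the 3S configuration, H2, 50 bar, MeOH) gives (3S)-4-[4-benzyloxy-6-(4-benzyloxy-3-methoxybenzoyl)-2,3-dimethoxyphenyl]-3-(methoxycarbonyl)butanoic acid F11, and methylation (MeI, K2CO3, DMF) returns 11.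

**Further compounds**
F1 | step 5 | 4-benzyloxy-2,3-dimethoxybenzaldehyde | COc1c(C=O)ccc(OCc2ccccc2)c1OC
F2 | step 5 | lithium (4-benzyloxy-2,3-dimethoxyphenyl){[2-(dimethylamino)ethyl](methyl)amino}methanolate | COc1c(C([O-])N(C)CCN(C)C)ccc(OCc2ccccc2)c1OC.[Li+]
F3 | step 5 | lithium (4-benzyloxy-6-lithio-2,3-dimethoxyphenyl){[2-(dimethylamino)ethyl](methyl)amino}methanolate | COc1c(C([O-])N(C)CCN(C)C)c([Li])cc(OCc2ccccc2)c1OC.[Li+]
F4 | step 5 | 4-benzyloxy-N,3-dimethoxy-N-methylbenzamide | COc1cc(C(=O)N(C)OC)ccc1OCc1ccccc1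
F5 | step 5 | 4-benzyloxy-6-(4-benzyloxy-3-methoxybenzoyl)-2,3-dimethoxybenzaldehyde | COc1c(C=O)c(C(=O)c2ccc(OCc3ccccc3)c(OC)c2)cc(OCc2ccccc2)c1OC
F6 | step 8 | dimethyl (3S)-7-benzyloxy-1-(4-benzyloxy-3-methoxyphenyl)-1-hydroxy-5,6-dimethoxy-1,2,3,4-tetrahydronaphthalene-2,3-dicarboxylate | COc1cc(C2(O)c3cc(OCc4ccccc4)c(OC)c(OC)c3C[C@H](C(=O)OC)C2C(=O)OC)ccc1OCc1ccccc1
F7 | step 8 | dimethyl (3S)-7-benzyloxy-1-(4-benzyloxy-3-methoxyphenyl)-5,6-dimethoxy-3,4-dihydronaphthalene-2,3-dicarboxylate | COc1cc(C2=C(C(=O)OC)[C@@H](C(=O)OC)Cc3c(OC)c(OC)c(OCc4ccccc4)cc32)ccc1OCc1ccccc1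
F8 | step 8 | dimethyl (1R,2R,3S)-7-hydroxy-1-(4-hydroxy-3-methoxyphenyl)-5,6-dimethoxy-1,2,3,4-tetrahydronaphthalene-2,3-dicarboxylate | COc1cc([C@@H]2c3cc(O)c(OC)c(OC)c3C[C@H](C(=O)OC)[C@@H]2C(=O)OC)ccc1O
F9 | step 8 | dimethyl (1R,2S,3S)-7-hydroxy-1-(4-hydroxy-3-methoxyphenyl)-5,6-dimethoxy-1,2,3,4-tetrahydronaphthalene-2,3-dicarboxylate | COc1cc([C@@H]2c3cc(O)c(OC)c(OC)c3C[C@H](C(=O)OC)[C@H]2C(=O)OC)ccc1O
F10 | step 6 | (E)-4-[4-benzyloxy-6-(4-benzyloxy-3-methoxybenzoyl)-2,3-dimethoxyphenyl]-3-(methoxycarbonyl)but-3-enoic acid | OC(=O)C/C(C(=O)OC)=C\c1c(OC)c(OC)c(OCc2ccccc2)cc1C(=O)c1ccc(OCc2ccccc2)c(OC)c1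
F11 | step 6 | (3S)-4-[4-benzyloxy-6-(4-benzyloxy-3-methoxybenzoyl)-2,3-dimethoxyphenyl]-3-(methoxycarbonyl)butanoic acid | OC(=O)C[C@@H](C(=O)OC)Cc1c(OC)c(OC)c(OCc2ccccc2)cc1C(=O)c1ccc(OCc2ccccc2)c(OC)c1
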